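Everything rests on disconnecting ring A at C3–C4. A primary C3 radical, released from an iodide, attacks the inner carbon C4 of a C5 ethynyl carbinol in a 6-exo-dig closure; one operation forms ring A of the trans-decalin and leaves the exocyclic C4=C15 methylene beside the C5 tertiary alcohol. The feature exploited is that the C15=C4–C5(OH) unit of ring A maps onto an ethynyl carbinol, so only the C3–C4 bond is missing. The precursor is a ring B cyclohexanol with the C5 ethynyl group, a quaternary C10 carrying a CH(OSiR3)CH2CH2I arm (C1–C3) and a ketal-masked acetyl group at C7; the C1 bromide and the triene are added afterwards.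

Key step: step 13

Numbering: target decalin numbering is used throughout (ring A = C1–C5 and C10, ring B = C5–C10, C14 = methyl on C10, C15 = methylene carbon on C4, C11 = side-chain carbon on C7).
Remark on the chemistry: C1 is carried as the (S)-silyl ether (axial in ring A), opposite in space to the equatorial C1–Br bond of the target, so that bromide can enter with inversion; C5, C7 and C10 have the target arrangement from the step that sets each.
Assumption: (−)-Ipc2B(allyl), the allylborane made from (+)-α-pinene, is taken to add to the Si face of the α-quaternary aldehyde as it does with other α-branched aldehydes.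

Step 1
Reactants: 1 cyclohex-2-en-1-one; 2 isopropenylboronic acid pinacol ester
Product: 3 (R)-3-(prop-1-en-2-yl)cyclohexan-1-one
Conditions: [Rh(cod)Cl]2 (1.5 mol %), (R)-BINAP (3.3 mol %), KOH (0.2 equiv), 1,4-dioxane/H2O 10:1, 40 °C
Reagents that add atoms: none
Why: Hayashi–Miyaura conjugate addition, in which the alkenylrhodium species inserts the enone inside the (R)-BINAP pocket that delivers aryl and alkenyl groups to cyclohexenone with the (R) sense, so C7 should be set under catalyst control.

Step 2
Reactants: 3 (R)-3-(prop-1-en-2-yl)cyclohexan-1-one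
Product: 4 (5R,2Z)-2-(hydroxymethylidene)-5-(prop-1-en-2-yl)cyclohexan-1-one
Conditions: HCO2Et, NaH, EtOH (cat.), THF, 0 °C → rt; then aq. HCl
Reagents that add atoms: ethyl formate (CCOC=O)
Why: Claisen formylation under equilibrating conditions, where the chelated enolate of the 1,3-dicarbonyl product is the thermodynamic sink and should form at the α-carbon remote from the C7 substituent (the future C10), as is usual for 3-substituted cyclohexanones; no stereocentre is created.

Step 3
Reactants: 4 (5R,2Z)-2-(hydroxymethylidene)-5-(prop-1-en-2-yl)cyclohexan-1-one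
Product: 5 (1S,4R)-1-methyl-2-oxo-4-(prop-1-en-2-yl)cyclohexane-1-carbaldehyde (methyl cis to isopropenyl)
Conditions: MeI, K2CO3, acetone, reflux
Reagents that add atoms: methyl iodide (CI)
Why: C-alkylation of a β-keto aldehyde enolate, in which methyl iodide should approach C10 along the axial trajectory of the half-chair that keeps the C7 isopropenyl group equatorial, so the methyl enters cis to that group and the formyl group ends equatorial, which sets C10; the minor C10 epimer and any O-methylated material would be removed by chromatography.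

Step 4
Reactants: 5 (1S,4R)-1-methyl-2-oxo-4-(prop-1-en-2-yl)cyclohexane-1-carbaldehyde
Product: 7 (1S,4R)-4-acetyl-1-methyl-2-oxocyclohexane-1-carbaldehyde, via secondary ozonide 6 (not isolated)
Conditions: O3, CH2Cl2, −78 °C (Sudan Red 7B); then PPh3, −78 °C → rt
Reagents that add atoms: ozone ([O-][O+]=O)
Why: Ozonolysis with reductive work-up, in which the 1,1-disubstituted alkene is the only site that reacts at −78 °C before the dye end point, and C7, now α to the acetyl group, already holds its more stable equatorial arrangement so that it cannot be lost by enolisation.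

Step 5
Reactants: 7 (1S,4R)-4-acetyl-1-methyl-2-oxocyclohexane-1-carbaldehyde
Product: 9 (2S,5R)-5-acetyl-2-[(1S)-1-hydroxybut-3-en-1-yl]-2-methylcyclohexan-1-one, via borinate ester 8 (not isolated)
Conditions: (−)-Ipc2B(allyl) (salt-free, 1.2 equiv), Et2O, −100 → −78 °C; then HOCH2CH2NH2, rt
Reagents that add atoms: (−)-B-allyldiisopinocampheylborane (C=CCB([C@@H]1C[C@@H]2C[C@H]([C@H]1C)C2(C)C)[C@@H]1C[C@@H]2C[C@H]([C@H]1C)C2(C)C)
Why: Brown allylboration, which at this temperature is far faster with the aldehyde than with either ketone and whose chair transition state should deliver allyl to the Si face under reagent control, setting C1 as (S), because the quaternary C10 (methyl versus ring CH2) offers little bias of its own; the non-basic work-up avoids retro-aldol cleavage.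

Step 6
Reactants: 9 (2S,5R)-5-acetyl-2-[(1S)-1-hydroxybut-3-en-1-yl]-2-methylcyclohexan-1-one
Product: 10 (2S,5R)-5-acetyl-2-[(1S)-1-(tert-butyldimethylsilyloxy)but-3-en-1-yl]-2-methylcyclohexan-1-one
Conditions: TBSOTf, 2,6-lutidine, CH2Cl2, −78 → 0 °C
Reagents that add atoms: tert-butyldimethylsilyl trifluoromethanesulfonate (CC(C)(C)[Si](C)(C)OS(=O)(=O)C(F)(F)F)
Why: Silylation with a silyl triflate, chosen because the neopentyl secondary alcohol is too hindered for the chloride; the ether also blocks retro-aldol cleavage in the basic steps that follow.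

Step 7
Reactants: 10 (2S,5R)-5-acetyl-2-[(1S)-1-(tert-butyldimethylsilyloxy)but-3-en-1-yl]-2-methylcyclohexan-1-one
Product: 11 (2S,5R)-2-[(1S)-1-(tert-butyldimethylsilyloxy)but-3-en-1-yl]-2-methyl-5-(2-methyl-1,3-dioxolan-2-yl)cyclohexan-1-one
Conditions: HOCH2CH2OH, PPTS (cat.), benzene, reflux (Dean–Stark)
Reagents that add atoms: ethane-1,2-diol (OCCO)
Why: Acid-catalysed ketalisation with azeotropic removal of water, in which the unhindered methyl ketone reacts while the ring ketone, flanked by the quaternary C10 and its bulky silyloxyalkyl arm, should remain free.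

Step 8
Reactants: 11 (2S,5R)-2-[(1S)-1-(tert-butyldimethylsilyloxy)but-3-en-1-yl]-2-methyl-5-(2-methyl-1,3-dioxolan-2-yl)cyclohexan-1-one
Product: 12 enol ether with C5=CH(OMe) in place of the C5 carbonyl of 11 (E/Z mixture)
Conditions: Ph3P(CH2OMe)Cl, KN(SiMe3)2, THF, 0 → 50 °C
Reagents that add atoms: (methoxymethyl)triphenylphosphonium chloride (COC[P+](c1ccccc1)(c1ccccc1)c1ccccc1.[Cl-])
Why: Wittig olefination with the methoxymethylene ylide, the standard one-carbon homologation of 2,2-disubstituted cyclohexanones; the C5 ketone is the only carbonyl left, nothing can be eliminated because C10 is quaternary, and the alkene geometry does not matter.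

Step 9
Reactants: 12 enol ether (E/Z mixture)
Product: 14 (1S,2S,5R)-2-[(1S)-1-(tert-butyldimethylsilyloxy)but-3-en-1-yl]-1-hydroxy-2-methyl-5-(2-methyl-1,3-dioxolan-2-yl)cyclohexane-1-carbaldehyde, via methoxy epoxide 13 (not isolated)
Conditions: DMDO, acetone/CH2Cl2, −78 → −30 °C; then THF/aq. buffer pH 4, 0 °C
Reagents that add atoms: dimethyldioxirane (CC1(C)OO1); water (O)
Why: Epoxidation of an enol ether followed by hydrolysis of the alkoxy epoxide (Rubottom-type oxidation), in which the dioxirane should attack the electron-rich enol ether far faster than the terminal alkene and from the α face, anti to the axial C10 methyl that shields the β face, so the C5–O bond becomes axial and the formyl carbon C4 equatorial, which sets C5.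

Step 10
Reactants: 14 α-hydroxy aldehyde
Product: 15 (1R,2S,5R)-2-[(1S)-1-(tert-butyldimethylsilyloxy)but-3-en-1-yl]-1-ethynyl-2-methyl-5-(2-methyl-1,3-dioxolan-2-yl)cyclohexan-1-ol
Conditions: MeC(O)C(N2)P(O)(OMe)2, K2CO3, MeOH, 0 °C → rt
Reagents that add atoms: dimethyl (1-diazo-2-oxopropyl)phosphonate (CC(=O)C(=[N+]=[N-])P(=O)(OC)OC)
Why: Seyferth–Gilbert homologation in the Ohira–Bestmann version, which converts the non-enolisable tertiary α-hydroxy aldehyde into the terminal alkyne (C4≡C15) under mild K2CO3/MeOH conditions without touching C5.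

Step 11
Reactants: 15 ethynyl carbinol with the but-3-enyl arm
Product: 17 (1R,2S,5R)-2-[(1S)-1-(tert-butyldimethylsilyloxy)-3-hydroxypropyl]-1-ethynyl-2-methyl-5-(2-methyl-1,3-dioxolan-2-yl)cyclohexan-1-ol, via secondary ozonide 16 (not isolated)
Conditions: O3, CH2Cl2, −78 °C (Sudan Red 7B); then NaBH4, EtOH, −78 → 0 °C
Reagents that add atoms: ozone ([O-][O+]=O)
Why: Ozonolysis with NaBH4 work-up, relying on the much higher reactivity of the monosubstituted alkene than of the terminal alkyne towards ozone and on the dye to stop the gas stream in time; hydride then reduces the ozonide to the primary C3 alcohol.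

Step 12
Reactants: 17 C3 primary alcohol
Product: 18 (1R,2S,5R)-2-[(1S)-1-(tert-butyldimethylsilyloxy)-3-iodopropyl]-1-ethynyl-2-methyl-5-(2-methyl-1,3-dioxolan-2-yl)cyclohexan-1-ol
Conditions: I2, PPh3, imidazole, CH2Cl2, 0 °C → rt
Reagents that add atoms: iodine (II)
Why: Appel-type iodination (Garegg–Samuelsson conditions), in which only the primary alcohol forms the oxyphosphonium ion that iodide displaces, the tertiary propargylic alcohol being inert.

Step 13
Reactants: 18 C3 iodide with C5 ethynyl carbinol
Product: 19 (1S,4aR,6R,8aS)-1-(tert-butyldimethylsilyloxy)-8a-methyl-4-methylidene-6-(2-methyl-1,3-dioxolan-2-yl)octahydronaphthalen-4a(2H)-ol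
Conditions: (Me3Si)3SiH (1.3 equiv) and AIBN (0.2 equiv) by syringe pump over 8 h, toluene (0.005 M), 80 °C
Reagents that add atoms: none
Why: Radical chain cyclisation: the silyl radical abstracts iodine from C3, the primary radical adds to the nearer alkyne carbon C4, and the C15 vinyl radical takes hydrogen from the silane, which carries the chain. The closest known reaction is the 6-exo-dig cyclisation of hept-6-ynyl radicals generated from primary iodides under stannane or silane conditions, which gives methylenecyclohexanes. Ring A closes in the 6-exo-dig mode through a chair in which C1 and C4 are both equatorial on ring B, so only the trans-fused decalin can form. No stereocentre is created, since C1, C5, C7 and C10 are carried through and C4 becomes sp2. The step needs ring closure to outrun hydrogen transfer to the open-chain radical, attack at C4 and not at C15, and iodine abstraction in preference to silyl radical addition to the alkyne. Slow addition of the silane at high dilution and 80 °C, the fully substituted C5 and C10 in the tether, the terminal alkyne and the weak C–I bond should secure these.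

Step 14
Reactants: 19 decalin with C11 dioxolane
Product: 20 (1S,4aR,6R,8aS)-6-acetyl-1-(tert-butyldimethylsilyloxy)-8a-methyl-4-methylideneoctahydronaphthalen-4a(2H)-ol
Conditions: PPTS (cat.), acetone/H2O 10:1, 50 °C
Reagents that add atoms: water (O)
Why: Acid-catalysed ketal hydrolysis, with pyridinium tosylate mild enough to leave the silyl ether and the tertiary allylic alcohol alone.

Step 15
Reactants: 20 methyl ketone
Product: 22 (1S,4aR,6R,8aS)-1-(tert-butyldimethylsilyloxy)-6-ethynyl-8a-methyl-4-methylideneoctahydronaphthalen-4a(2H)-ol, via enol phosphate 21 (not isolated)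
Conditions: LiN(i-Pr)2 (2.1 equiv), THF, −78 °C; ClP(O)(OEt)2 (1.05 equiv), −78 → 0 °C; then LiN(i-Pr)2 (2.5 equiv), −78 °C → rt; aq. NH4Cl
Reagents that add atoms: none
Why: Enol phosphate elimination (Negishi alkyne synthesis from methyl ketones), in which kinetic deprotonation takes the methyl group after the C5 alkoxide has formed, O-phosphorylation of the enolate should outpace that of the hindered tertiary alkoxide, and excess amide base eliminates phosphate to the acetylide, which also shields C7 from epimerisation.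

Step 16
Reactants: 22 C7 terminal alkyne
Product: 24 (1S,4aR,6R,8aS)-1-(tert-butyldimethylsilyloxy)-6-[(E)-1-iodoprop-1-en-2-yl]-8a-methyl-4-methylideneoctahydronaphthalen-4a(2H)-ol, via alkenylalane 23 (not isolated)
Conditions: AlMe3 (3.5 equiv), Cp2ZrCl2 (0.25 equiv), CH2Cl2, 0 °C → rt; then I2, THF, −30 → 0 °C
Reagents that add atoms: trimethylaluminium (C[Al](C)C); iodine (II)
Why: Cp2ZrCl2-catalysed carboalumination (Negishi) followed by iodinolysis, in which methyl and aluminium add syn across the alkyne with methyl on the inner carbon C11 and iodine replaces aluminium with retention, giving the (E)-iodoalkene; the 1,1-disubstituted C4 alkene is inert and the alcohol is only converted into its aluminium alkoxide.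

Step 17
Reactants: 24 silyl ether
Product: 25 (1S,4aR,6R,8aS)-6-[(E)-1-iodoprop-1-en-2-yl]-8a-methyl-4-methylideneoctahydronaphthalene-1,4a(2H)-diol
Conditions: n-Bu4NF, THF, rt → 45 °C
Reagents that add atoms: none
Why: Fluoride-mediated desilylation driven by the Si–F bond, with gentle warming to compensate for the hindered axial position; neither the iodoalkene nor the allylic alcohol is affected.

Step 18
Reactants: 25 diol (C1 hydroxyl axial)
Product: 26 (1R,4aR,6R,8aR)-1-bromo-6-[(E)-1-iodoprop-1-en-2-yl]-8a-methyl-4-methylideneoctahydronaphthalen-4a(2H)-ol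
Conditions: CBr4, P(n-C8H17)3, toluene, 0 → 70 °C
Reagents that add atoms: carbon tetrabromide (BrC(Br)(Br)Br)
Why: Appel-type bromination with a small, nucleophilic trialkylphosphine as applied to hindered secondary carbinols, in which the secondary C1 hydroxyl should be activated in preference to the tertiary C5 hydroxyl and bromide displaces the oxyphosphonium group from the β face with inversion, turning the axial (1S)-alcohol into the equatorial (1R)-bromide; displacement next to the quaternary C10 is slow and this is the weakest step after ring closure.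

Step 19
Reactants: 27 2-methylbut-1-en-3-yne; 28 pinacolborane
Product: 29 (E)-4,4,5,5-tetramethyl-2-(3-methylbuta-1,3-dien-1-yl)-1,3,2-dioxaborolane
Conditions: Cp2Zr(H)Cl (5 mol %), Et3N (10 mol %), neat, 60 °C
Reagents that add atoms: none
Why: Cp2Zr(H)Cl-catalysed hydroboration of a terminal alkyne, a syn anti-Markovnikov addition that should give the (E)-dienylboronate and leave the 1,1-disubstituted alkene alone.

Step 20
Reactants: 26 bromo iodoalkene; 29 (E)-dienylboronate
Product: 30 (1R,4aR,6R,8aR)-1-bromo-8a-methyl-4-methylidene-6-[(2E,4E)-6-methylhepta-2,4,6-trien-2-yl]octahydronaphthalen-4a(2H)-ol (target)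
Conditions: Pd(PPh3)4 (5 mol %), aq. K3PO4, THF, 40 °C
Reagents that add atoms: none
Why: Suzuki–Miyaura coupling, in which zerovalent palladium inserts into the C(sp2)–I bond much faster than into the hindered secondary C–Br bond and both alkenyl partners couple with retention, completing the (E,E)-triene; the mild phosphate base should keep the 1,3-bromohydrin from closing to an oxetane.

Compound list
1 | cyclohex-2-en-1-one | O=C1C=CCCC1 | starting material
2 | isopropenylboronic acid pinacol ester | CC(=C)B1OC(C)(C)C(C)(C)O1 | starting material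
3 | (R)-3-(prop-1-en-2-yl)cyclohexan-1-one | CC(=C)[C@@H]1CCCC(=O)C1 | intermediate
4 | (5R,2Z)-2-(hydroxymethylidene)-5-(prop-1-en-2-yl)cyclohexan-1-one | CC(=C)[C@@H]1CC/C(=C/O)C(=O)C1 | intermediate
5 | (1S,4R)-1-methyl-2-oxo-4-(prop-1-en-2-yl)cyclohexane-1-carbaldehyde | CC(=C)[C@@H]1CC[C@@](C)(C=O)C(=O)C1 | intermediate
6 | secondary ozonide of 5 (3-methyl-1,2,4-trioxolan-3-yl group at C7) | CC1(OCOO1)[C@@H]2CC[C@@](C)(C=O)C(=O)C2 | intermediate
7 | (1S,4R)-4-acetyl-1-methyl-2-oxocyclohexane-1-carbaldehyde | CC(=O)[C@@H]1CC[C@@](C)(C=O)C(=O)C1 | intermediate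
8 | O-bis(isopinocampheyl)boryl ether of 9 | CC(=O)[C@@H]1CC[C@@](C)([C@@H](OB([C@@H]2C[C@@H]3C[C@H]([C@H]2C)C3(C)C)[C@@H]2C[C@@H]3C[C@H]([C@H]2C)C3(C)C)CC=C)C(=O)C1 | intermediate
9 | (2S,5R)-5-acetyl-2-[(1S)-1-hydroxybut-3-en-1-yl]-2-methylcyclohexan-1-one | CC(=O)[C@@H]1CC[C@@](C)([C@@H](O)CC=C)C(=O)C1 | intermediate
10 | (2S,5R)-5-acetyl-2-[(1S)-1-(tert-butyldimethylsilyloxy)but-3-en-1-yl]-2-methylcyclohexan-1-one | CC(=O)[C@@H]1CC[C@@](C)([C@@H](O[Si](C)(C)C(C)(C)C)CC=C)C(=O)C1 | intermediate
11 | (2S,5R)-2-[(1S)-1-(tert-butyldimethylsilyloxy)but-3-en-1-yl]-2-methyl-5-(2-methyl-1,3-dioxolan-2-yl)cyclohexan-1-one | CC1(OCCO1)[C@@H]2CC[C@@](C)([C@@H](O[Si](C)(C)C(C)(C)C)CC=C)C(=O)C2 | intermediate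
12 | C5 methoxymethylidene enol ether of 11 (E/Z mixture) | CC1(OCCO1)[C@@H]2CC[C@@](C)([C@@H](O[Si](C)(C)C(C)(C)C)CC=C)C(=COC)C2 | intermediate
13 | spiro methoxy epoxide of 12 (epoxide oxygen α on C5) | CC1(OCCO1)[C@@H]2CC[C@@](C)([C@@H](O[Si](C)(C)C(C)(C)C)CC=C)[C@@]3(OC3OC)C2 | intermediate
14 | (1S,2S,5R)-2-[(1S)-1-(tert-butyldimethylsilyloxy)but-3-en-1-yl]-1-hydroxy-2-methyl-5-(2-methyl-1,3-dioxolan-2-yl)cyclohexane-1-carbaldehyde | CC1(OCCO1)[C@@H]2CC[C@@](C)([C@@H](O[Si](C)(C)C(C)(C)C)CC=C)[C@](O)(C=O)C2 | intermediate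
15 | (1R,2S,5R)-2-[(1S)-1-(tert-butyldimethylsilyloxy)but-3-en-1-yl]-1-ethynyl-2-methyl-5-(2-methyl-1,3-dioxolan-2-yl)cyclohexan-1-ol | CC1(OCCO1)[C@@H]2CC[C@@](C)([C@@H](O[Si](C)(C)C(C)(C)C)CC=C)[C@](O)(C#C)C2 | intermediate
16 | secondary ozonide of 15 (1,2,4-trioxolan-3-ylmethyl group on C1) | CC1(OCCO1)[C@@H]2CC[C@@](C)([C@@H](O[Si](C)(C)C(C)(C)C)CC3OCOO3)[C@](O)(C#C)C2 | intermediate
17 | (1R,2S,5R)-2-[(1S)-1-(tert-butyldimethylsilyloxy)-3-hydroxypropyl]-1-ethynyl-2-methyl-5-(2-methyl-1,3-dioxolan-2-yl)cyclohexan-1-ol | CC1(OCCO1)[C@@H]2CC[C@@](C)([C@@H](O[Si](C)(C)C(C)(C)C)CCO)[C@](O)(C#C)C2 | intermediate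
18 | (1R,2S,5R)-2-[(1S)-1-(tert-butyldimethylsilyloxy)-3-iodopropyl]-1-ethynyl-2-methyl-5-(2-methyl-1,3-dioxolan-2-yl)cyclohexan-1-ol | CC1(OCCO1)[C@@H]2CC[C@@](C)([C@@H](O[Si](C)(C)C(C)(C)C)CCI)[C@](O)(C#C)C2 | intermediate
19 | (1S,4aR,6R,8aS)-1-(tert-butyldimethylsilyloxy)-8a-methyl-4-methylidene-6-(2-methyl-1,3-dioxolan-2-yl)octahydronaphthalen-4a(2H)-ol | CC1(OCCO1)[C@@H]2CC[C@@]3(C)[C@@H](O[Si](C)(C)C(C)(C)C)CCC(=C)[C@]3(O)C2 | intermediate
20 | (1S,4aR,6R,8aS)-6-acetyl-1-(tert-butyldimethylsilyloxy)-8a-methyl-4-methylideneoctahydronaphthalen-4a(2H)-ol | CC(=O)[C@@H]1CC[C@@]2(C)[C@@H](O[Si](C)(C)C(C)(C)C)CCC(=C)[C@]2(O)C1 | intermediate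
21 | diethyl enol phosphate of 20 (C11=CH2) | C=C(OP(=O)(OCC)OCC)[C@@H]1CC[C@@]2(C)[C@@H](O[Si](C)(C)C(C)(C)C)CCC(=C)[C@]2(O)C1 | intermediate
22 | (1S,4aR,6R,8aS)-1-(tert-butyldimethylsilyloxy)-6-ethynyl-8a-methyl-4-methylideneoctahydronaphthalen-4a(2H)-ol | C#C[C@@H]1CC[C@@]2(C)[C@@H](O[Si](C)(C)C(C)(C)C)CCC(=C)[C@]2(O)C1 | intermediate
23 | (E)-alkenyldimethylalane from 22 (as its C5 dimethylaluminium alkoxide) | C[Al](C)/C=C(\C)[C@@H]1CC[C@@]2(C)[C@@H](O[Si](C)(C)C(C)(C)C)CCC(=C)[C@]2(O[Al](C)C)C1 | intermediate
24 | (1S,4aR,6R,8aS)-1-(tert-butyldimethylsilyloxy)-6-[(E)-1-iodoprop-1-en-2-yl]-8a-methyl-4-methylideneoctahydronaphthalen-4a(2H)-ol | I/C=C(\C)[C@@H]1CC[C@@]2(C)[C@@H](O[Si](C)(C)C(C)(C)C)CCC(=C)[C@]2(O)C1 | intermediate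
25 | (1S,4aR,6R,8aS)-6-[(E)-1-iodoprop-1-en-2-yl]-8a-methyl-4-methylideneoctahydronaphthalene-1,4a(2H)-diol | I/C=C(\C)[C@@H]1CC[C@@]2(C)[C@@H](O)CCC(=C)[C@]2(O)C1 | intermediate
26 | (1R,4aR,6R,8aR)-1-bromo-6-[(E)-1-iodoprop-1-en-2-yl]-8a-methyl-4-methylideneoctahydronaphthalen-4a(2H)-ol | I/C=C(\C)[C@@H]1CC[C@@]2(C)[C@H](Br)CCC(=C)[C@]2(O)C1 | intermediate
27 | 2-methylbut-1-en-3-yne | C=C(C)C#C | starting material
28 | pinacolborane (4,4,5,5-tetramethyl-1,3,2-dioxaborolane) | [H]B1OC(C)(C)C(C)(C)O1 | starting material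
29 | (E)-4,4,5,5-tetramethyl-2-(3-methylbuta-1,3-dien-1-yl)-1,3,2-dioxaborolane | C=C(C)/C=C/B1OC(C)(C)C(C)(C)O1 | intermediate
30 | (1R,4aR,6R,8aR)-1-bromo-8a-methyl-4-methylidene-6-[(2E,4E)-6-methylhepta-2,4,6-trien-2-yl]octahydronaphthalen-4a(2H)-ol | C=C(C)/C=C/C=C(\C)[C@@H]1CC[C@@]2(C)[C@H](Br)CCC(=C)[C@]2(O)C1 | target

Total step count: 20. Longest linear sequence: 19 (steps 1–18 and 20; step 19 makes the side-chain fragment).

Steps most likely to fail

Step 18 (bromide with inversion at C1). Substitution next to the quaternary C10 may be outrun by anti elimination towards C2, by a 1,2-shift of the antiperiplanar C10 methyl, or by activation of the tertiary allylic C5 hydroxyl through a cyclic phosphorane. The fallback sets out from diol 25: selective sulfonylation of the secondary hydroxyl (Tf2O, 2,6-di-tert-butyl-4-methylpyridine, CH2Cl2, −60 °C) would give the C1 trifluoromethanesulfonate F1, which is displaced by naked bromide in a non-ionising medium (n-Bu4NBr, toluene, −40 → 0 °C), a sulfonate displacement in place of the oxyphosphonium route, and the sequence comes back at bromide 26.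

Step 13 (radical ring closure). Hydrogen transfer from the silane to the open-chain C3 radical may compete with the comparatively slow 6-exo-dig closure, and prolonged heating may let the C5 hydroxyl alkylate at C3. The fallback sets out from iodide 18 and removes the hydride donor: iodine atom-transfer cyclisation ((n-Bu3Sn)2 (10 mol %), sunlamp, benzene, 80 °C), in which the C3 radical can only cyclise and the C15 vinyl radical takes iodine from 18, would give the C15 vinyl iodide F2 (E/Z mixture). Hydrodeiodination of F2 with (Me3Si)3SiH and Et3B/air in toluene at 0 °C then comes back at decalin 19.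

Step 8 (olefination of the hindered C5 ketone). The basic ylide may enolise the ketone towards C6 or fail to add beside the quaternary C10. The fallback sets out from ketone 11: addition of the small, highly nucleophilic Me3SiCH(Li)OMe (from MeOCH2SiMe3 and s-BuLi, THF, −78 °C) would give the β-hydroxysilane F3, and Peterson elimination with KH in THF comes back at enol ether 12.

Further compounds
F1 | step 18 | (1S)-C1 trifluoromethanesulfonate of diol 25 | I/C=C(\C)[C@@H]1CC[C@@]2(C)[C@@H](OS(=O)(=O)C(F)(F)F)CCC(=C)[C@]2(O)C1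
F2 | step 13 | C15 vinyl iodide of decalin 19 (E/Z mixture) | CC1(OCCO1)[C@@H]2CC[C@@]3(C)[C@@H](O[Si](C)(C)C(C)(C)C)CCC(=CI)[C@]3(O)C2
F3 | step 8 | C5 adduct of 11 with methoxy(trimethylsilyl)methyllithium (β-hydroxysilane, mixture at the new centres) | CC1(OCCO1)[C@@H]2CC[C@@](C)([C@@H](O[Si](C)(C)C(C)(C)C)CC=C)C(O)(C(OC)[Si](C)(C)C)C2
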